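**Labels used below:** C1–C15 are the germacranolide positions of the target: C1 ketone, C2=C3 furanone alkene, C4(C15H3)=C5 (Z), C6 ester carbinol, C7, C8 lactone carbinol, C9H2, C10 (C14H3, furanone O), C11=C13H2, C12 lactone C=O. The target is (4Z,6S,7R,8S,10S) with a (2S,3S)-epoxyangelate.

## Retrosynthetic overview

1. C6 ester last: Mitsunobu inversion of the (6R)-alcohol 30 with (2S,3S)-epoxyangelic acid 34 (Sharpless epoxidation of angelyl alcohol, then oxidation).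
2. Furanone (third ring): gold-catalysed 5-endo cyclization of C10–OH onto a cyclic ynone; ten-membered carbocycle (second ring): intramolecular CrCl2/NiCl2 alkynylation closing C1–C2.
3. Key union, C6–C7: intermolecular chromium-mediated carbonyl allylation of (Z)-enynal 19 with bromolactone 17; the butenolide (first ring) becomes the trans α-methylidene lactone.
4. Bromolactone 17 from L-malic acid: C10 by Seebach methylation, C8 by Noyori reduction of an ynone, butenolide by hydroalumination–iodination and Pd carbonylation.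
5. Ring order: lactone, then ten-membered ring, then 3(2H)-furanone.

## Route

Step 1
Reactants: 1 L-malic acid
Product: 2 2-[(2S,4S)-2-tert-butyl-5-oxo-1,3-dioxolan-4-yl]acetic acid
Conditions: t-BuCHO, TsOH·H2O (cat.), H2SO4 (cat.), pentane, reflux, Dean–Stark
Reagents that add atoms: pivalaldehyde, CC(C)(C)C=O
Why: Seebach acetalization of the α-hydroxy acid gives the favoured cis-dioxolanone and leaves the β-carboxyl free; the stereocentre is that of L-malic acid.

Step 2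
Reactants: 2
Product: 4 2-[(2S,4S)-2-tert-butyl-4-methyl-5-oxo-1,3-dioxolan-4-yl]acetic acid, via dilithium enolate-carboxylate 3 (not isolated)
Conditions: LiN(SiMe3)2 (2.2 equiv), THF, −78 °C; MeI, −78 to −20 °C; aq. HCl
Reagents that add atoms: iodomethane, CI
Why: Seebach self-regeneration of stereocentres: the enolate is methylated anti to the tert-butyl group, so CH3 replaces H with retention and sets the (S)-quaternary C10.

Step 3
Reactants: 4
Product: 5 (2S)-2-methylbutane-1,2,4-triol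
Conditions: LiAlH4, THF, 0 °C to reflux; Fieser work-up
Reagents that add atoms: none
Why: Hydride reduction of the acid and the dioxolanone (acetal carbon leaves as neopentyl alcohol) does not touch the quaternary centre.

Step 4
Reactants: 5
Product: 6 2-[(4S)-2,2,4-trimethyl-1,3-dioxolan-4-yl]ethan-1-ol
Conditions: Me2C(OMe)2, acetone, TsOH (cat.), rt
Reagents that add atoms: 2,2-dimethoxypropane, COC(C)(C)OC
Why: Thermodynamic ketalization prefers the five-membered acetonide on the 1,2-diol (C1/C10) and leaves the primary C8 alcohol free.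

Step 5
Reactants: 6
Product: 7 2-[(4S)-2,2,4-trimethyl-1,3-dioxolan-4-yl]acetaldehyde
Conditions: SO3·pyridine, DMSO, iPr2NEt, CH2Cl2, 0 °C
Reagents that add atoms: none
Why: Parikh–Doering oxidation is mild enough for the acetonide and the β-alkoxy aldehyde.

Step 6
Reactants: 7 and 8 tert-butyl(dimethyl)(prop-2-yn-1-yloxy)silane
Product: 10 5-{[tert-butyl(dimethyl)silyl]oxy}-1-[(4S)-2,2,4-trimethyl-1,3-dioxolan-4-yl]pent-3-yn-2-ol (C2 epimers), via lithium acetylide 9 (not isolated)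
Conditions: 8, n-BuLi, THF, −78 °C; then 7; aq. NH4Cl
Reagents that add atoms: none
Why: Acetylide addition to the aldehyde builds C7–C8; the carbinol epimers are both oxidized in the next step.

Step 7
Reactants: 10
Product: 11 5-{[tert-butyl(dimethyl)silyl]oxy}-1-[(4S)-2,2,4-trimethyl-1,3-dioxolan-4-yl]pent-3-yn-2-one
Conditions: Dess–Martin periodinane, NaHCO3, CH2Cl2, 0 °C to rt
Reagents that add atoms: none
Why: Dess–Martin oxidation of a propargylic alcohol to the ynone is neutral and leaves the acetonide and silyl ether intact.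

Step 8
Reactants: 11
Product: 12 (2S)-5-{[tert-butyl(dimethyl)silyl]oxy}-1-[(4S)-2,2,4-trimethyl-1,3-dioxolan-4-yl]pent-3-yn-2-ol
Conditions: RuCl[(S,S)-TsDPEN](p-cymene) (2 mol %), i-PrOH, rt
Reagents that add atoms: none
Why: Noyori asymmetric transfer hydrogenation of an alkynyl ketone; the (S,S) catalyst gives the (S)-propargylic alcohol (C8) under reagent control.

Step 9
Reactants: 12
Product: 14 (2S,3Z)-5-{[tert-butyl(dimethyl)silyl]oxy}-4-iodo-1-[(4S)-2,2,4-trimethyl-1,3-dioxolan-4-yl]pent-3-en-2-ol, via cyclic alkenylaluminate 13 (not isolated)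
Conditions: NaAlH2(OCH2CH2OMe)2 (Red-Al), THF, 0 °C to rt; I2, THF, −78 °C
Reagents that add atoms: iodine, II
Why: Hydroxyl-directed trans-hydroalumination puts Al on the distal alkyne carbon (C11), and iododealumination with retention gives the iodoalkene with iodine cis to the carbinol carbon.

Step 10
Reactants: 14
Product: 15 (5S)-3-({[tert-butyl(dimethyl)silyl]oxy}methyl)-5-{[(4S)-2,2,4-trimethyl-1,3-dioxolan-4-yl]methyl}furan-2(5H)-one
Conditions: PdCl2(PPh3)2 (5 mol %), CO (1 atm), K2CO3, THF, rt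
Reagents that add atoms: carbon monoxide, [C-]#[O+]
Why: Pd-catalysed carbonylative lactonization of a (Z)-γ-iodo allylic alcohol (Stille butenolide synthesis) closes the lactone onto the C8 oxygen without touching C8.

Step 11
Reactants: 15
Product: 16 (5S)-3-(hydroxymethyl)-5-{[(4S)-2,2,4-trimethyl-1,3-dioxolan-4-yl]methyl}furan-2(5H)-one
Conditions: HF·pyridine, pyridine, THF, 0 °C to rt
Reagents that add atoms: none
Why: Buffered fluoride desilylation frees the primary allylic alcohol without base (no γ-epimerization) and without cleaving the acetonide.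

Step 12
Reactants: 16
Product: 17 (5S)-3-(bromomethyl)-5-{[(4S)-2,2,4-trimethyl-1,3-dioxolan-4-yl]methyl}furan-2(5H)-one
Conditions: CBr4, PPh3, CH2Cl2, 0 °C
Reagents that add atoms: carbon tetrabromide, BrC(Br)(Br)Br
Why: Appel bromination converts the allylic alcohol to the allylic bromide under neutral conditions.

Step 13
Reactants: 18 (2Z)-3-methylpent-2-en-4-yn-1-ol
Product: 19 (2Z)-3-methylpent-2-en-4-ynal
Conditions: activated MnO2, CH2Cl2, rt, dark; used at once
Reagents that add atoms: none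
Why: MnO2 oxidation of the allylic alcohol is neutral, so the Z geometry (C3 and C6 cis on C4=C5) is kept.

Step 14
Reactants: 17 and 19
Product: 20 (4S,5S)-4-[(1R,2Z)-1-hydroxy-3-methylpent-2-en-4-yn-1-yl]-3-methylidene-5-{[(4S)-2,2,4-trimethyl-1,3-dioxolan-4-yl]methyl}oxolan-2-one
Conditions: CrCl2 (4 equiv), THF, 0 °C to rt
Reagents that add atoms: none
Why: Nozaki–Hiyama carbonyl allylation: the allylchromium reacts at its γ-carbon (C7) through a chair transition state on the butenolide face anti to the C8 side chain (7,8-trans lactone) with the aldehyde residue equatorial (anti adduct, 6R), giving the α-methylidene lactone and the C6 epimer that step 28 inverts.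

Step 15
Reactants: 20
Product: 21 (4R,5S)-4-[(1R,2Z)-1-{[tert-butyl(dimethyl)silyl]oxy}-3-methylpent-2-en-4-yn-1-yl]-3-methylidene-5-{[(4S)-2,2,4-trimethyl-1,3-dioxolan-4-yl]methyl}oxolan-2-one
Conditions: TBSOTf, 2,6-lutidine, CH2Cl2, −78 °C
Reagents that add atoms: tert-butyldimethylsilyl trifluoromethanesulfonate, CC(C)(C)[Si](C)(C)OS(=O)(=O)C(F)(F)F
Why: Silylation blocks the (Z)-enynol hydroxyl, which would otherwise cyclize onto the alkyne or translactonize (the C4 label changes, the geometry does not).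

Step 16
Reactants: 21
Product: 22 (4R,5S)-4-[(1R,2Z)-1-{[tert-butyl(dimethyl)silyl]oxy}-3-methylpent-2-en-4-yn-1-yl]-5-[(2S)-2,3-dihydroxy-2-methylpropyl]-3-methylideneoxolan-2-one
Conditions: CSA (cat.), MeOH, 0 °C
Reagents that add atoms: none
Why: Acid-catalysed transketalization removes the acetonide while the secondary TBS ether survives at 0 °C.

Step 17
Reactants: 22
Product: 23 (2S)-3-[(2S,3R)-3-[(1R,2Z)-1-{[tert-butyl(dimethyl)silyl]oxy}-3-methylpent-2-en-4-yn-1-yl]-4-methylidene-5-oxooxolan-2-yl]-2-hydroxy-2-methylpropanal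
Conditions: SO3·pyridine, DMSO, iPr2NEt, CH2Cl2, 0 °C
Reagents that add atoms: none
Why: Parikh–Doering oxidation takes only the primary C1 alcohol; the tertiary C10 alcohol cannot be oxidized and the aldehyde has no α-hydrogen.

Step 18
Reactants: 23
Product: 24 (2S)-3-[(2S,3R)-3-[(1R,2Z)-1-{[tert-butyl(dimethyl)silyl]oxy}-3-methylpent-2-en-4-yn-1-yl]-4-methylidene-5-oxooxolan-2-yl]-2-methyl-2-[(triethylsilyl)oxy]propanal
Conditions: TESOTf, 2,6-lutidine, CH2Cl2, −78 °C
Reagents that add atoms: triethylsilyl trifluoromethanesulfonate, CC[Si](CC)(CC)OS(=O)(=O)C(F)(F)F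
Why: Silyl triflate silylation caps the tertiary alcohol (no α-ketol shift or dimerization later) with a group more labile than TBS.

Step 19
Reactants: 24
Product: 25 (2S)-3-[(2S,3R)-3-[(1R,2Z)-1-{[tert-butyl(dimethyl)silyl]oxy}-5-iodo-3-methylpent-2-en-4-yn-1-yl]-4-methylidene-5-oxooxolan-2-yl]-2-methyl-2-[(triethylsilyl)oxy]propanal
Conditions: NIS, AgNO3 (10 mol %), acetone, rt, dark
Reagents that add atoms: N-iodosuccinimide, O=C1CCC(=O)N1I
Why: Silver-catalysed iodination of the terminal alkyne gives the 1-iodoalkyne needed for chromium insertion and touches nothing else.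

Step 20
Reactants: 25
Product: 26 (4Z,6R,7R,8S,10S)-6-{[tert-butyl(dimethyl)silyl]oxy}-1-hydroxy-10-[(triethylsilyl)oxy]germacra-4,11(13)-dien-2-yn-12,8-olide (C1 epimers)
Conditions: CrCl2 (8 equiv), NiCl2 (1 mol %), THF, rt, syringe-pump addition to 0.002 M
Reagents that add atoms: none
Why: Intramolecular Nozaki–Hiyama–Kishi alkynylation closes C1–C2 chemoselectively at the aldehyde under high dilution; the new C1 carbinol is oxidized next, so its configuration does not matter.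

Step 21
Reactants: 26
Product: 27 (4Z,6R,7R,8S,10S)-6-{[tert-butyl(dimethyl)silyl]oxy}-1-oxo-10-[(triethylsilyl)oxy]germacra-4,11(13)-dien-2-yn-12,8-olide
Conditions: Dess–Martin periodinane, NaHCO3, CH2Cl2, 0 °C
Reagents that add atoms: none
Why: Dess–Martin oxidation converts both propargylic epimers into the single cyclic ynone.

Step 22
Reactants: 27
Product: 28 (4Z,6R,7R,8S,10S)-6-{[tert-butyl(dimethyl)silyl]oxy}-10-hydroxy-1-oxogermacra-4,11(13)-dien-2-yn-12,8-olide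
Conditions: HF·pyridine, pyridine, THF, 0 °C
Reagents that add atoms: none
Why: Buffered fluoride removes the TES ether selectively while the C6 TBS ether stays, which keeps the C6 oxygen from attacking the ynone.

Step 23
Reactants: 28
Product: 29 (4Z,6R,7R,8S,10S)-6-{[tert-butyl(dimethyl)silyl]oxy}-3,10-epoxy-1-oxogermacra-2,4,11(13)-trien-12,8-olide
Conditions: Ph3PAuNTf2 (5 mol %), CH2Cl2, rt
Reagents that add atoms: none
Why: Gold-catalysed 5-endo-dig cycloisomerization of the α'-hydroxy ynone adds the C10 hydroxyl to C3 and gives the 3(2H)-furanone, with C10 unchanged.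

Step 24
Reactants: 29
Product: 30 (4Z,6R,7S,8S,10S)-3,10-epoxy-6-hydroxy-1-oxogermacra-2,4,11(13)-trien-12,8-olide
Conditions: HF·pyridine, THF, 0 °C to rt
Reagents that add atoms: none
Why: Acidic fluoride desilylation frees the C6 alcohol once the alkyne is gone (the C7 label changes, the geometry does not).

Step 25
Reactants: 31 angelic acid
Product: 32 (2Z)-2-methylbut-2-en-1-ol
Conditions: LiAlH4, Et2O, 0 °C to rt
Reagents that add atoms: none
Why: Hydride 1,2-reduction of the hindered unsaturated acid keeps the Z alkene.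

Step 26
Reactants: 32
Product: 33 [(2R,3S)-2,3-dimethyloxiran-2-yl]methanol
Conditions: Ti(OiPr)4 (10 mol %), D-(−)-diisopropyl tartrate (12 mol %), t-BuOOH, 4 Å MS, CH2Cl2, −20 °C
Reagents that add atoms: tert-butyl hydroperoxide, CC(C)(C)OO
Why: Sharpless asymmetric epoxidation; the D-(−)-tartrate delivers oxygen to the face that gives the (2R,3S)-epoxy alcohol, and syn addition keeps the two methyl groups trans.

Step 27
Reactants: 33
Product: 34 (2S,3S)-2,3-dimethyloxirane-2-carboxylic acid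
Conditions: RuCl3·xH2O (2 mol %), NaIO4, MeCN/CCl4/H2O, rt; used at once
Reagents that add atoms: water, O
Why: Sharpless RuO4 oxidation takes the primary alcohol to the acid without opening the epoxide (the C2 label changes from R to S, the geometry does not).

Step 28
Reactants: 30 and 34
Product: 35 (4Z,6S,7R,8S,10S)-6-{[(2S,3S)-2,3-dimethyloxirane-2-carbonyl]oxy}-3,10-epoxy-1-oxogermacra-2,4,11(13)-trien-12,8-olide
Conditions: PPh3, DIAD, toluene, 0 °C to rt
Reagents that add atoms: none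
Why: Mitsunobu esterification displaces the activated C6 oxygen by the carboxylate with SN2 inversion (6R to 6S); the alkene next to C6 is conjugated to the furanone, which disfavours ionization and allylic transposition.

## Compound list

1 | L-malic acid, (2S)-2-hydroxybutanedioic acid | OC(=O)C[C@H](O)C(=O)O | starting material
2 | 2-[(2S,4S)-2-tert-butyl-5-oxo-1,3-dioxolan-4-yl]acetic acid | OC(=O)C[C@@H]1O[C@H](C(C)(C)C)OC1=O | intermediate
3 | dilithium enolate-carboxylate of 2 | [Li+].[Li+].[O-]C(=O)CC1=C([O-])O[C@@H](C(C)(C)C)O1 | intermediate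
4 | 2-[(2S,4S)-2-tert-butyl-4-methyl-5-oxo-1,3-dioxolan-4-yl]acetic acid | OC(=O)C[C@]1(C)O[C@H](C(C)(C)C)OC1=O | intermediate
5 | (2S)-2-methylbutane-1,2,4-triol | OCC[C@](CO)(C)O | intermediate
6 | 2-[(4S)-2,2,4-trimethyl-1,3-dioxolan-4-yl]ethan-1-ol | OCC[C@@]1(C)COC(C)(C)O1 | intermediate
7 | 2-[(4S)-2,2,4-trimethyl-1,3-dioxolan-4-yl]acetaldehyde | O=CC[C@@]1(C)COC(C)(C)O1 | intermediate
8 | tert-butyl(dimethyl)(prop-2-yn-1-yloxy)silane | C#CCO[Si](C)(C)C(C)(C)C | starting material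
9 | lithium acetylide of 8 | [Li]C#CCO[Si](C)(C)C(C)(C)C | intermediate
10 | 5-{[tert-butyl(dimethyl)silyl]oxy}-1-[(4S)-2,2,4-trimethyl-1,3-dioxolan-4-yl]pent-3-yn-2-ol (C2 epimers) | CC(C)(C)[Si](C)(C)OCC#CC(O)C[C@@]1(C)COC(C)(C)O1 | intermediate
11 | 5-{[tert-butyl(dimethyl)silyl]oxy}-1-[(4S)-2,2,4-trimethyl-1,3-dioxolan-4-yl]pent-3-yn-2-one | CC(C)(C)[Si](C)(C)OCC#CC(=O)C[C@@]1(C)COC(C)(C)O1 | intermediate
12 | (2S)-5-{[tert-butyl(dimethyl)silyl]oxy}-1-[(4S)-2,2,4-trimethyl-1,3-dioxolan-4-yl]pent-3-yn-2-ol | CC(C)(C)[Si](C)(C)OCC#C[C@@H](O)C[C@@]1(C)COC(C)(C)O1 | intermediate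
13 | sodium alkenylaluminate from 12 (five-membered ring Al–O–C8–C7=C11, two 2-methoxyethoxy ligands on Al) | [Na+].COCCO[Al-]1(OCCOC)O[C@@H](C[C@@]2(C)COC(C)(C)O2)C=C1CO[Si](C)(C)C(C)(C)C | intermediate
14 | (2S,3Z)-5-{[tert-butyl(dimethyl)silyl]oxy}-4-iodo-1-[(4S)-2,2,4-trimethyl-1,3-dioxolan-4-yl]pent-3-en-2-ol | CC(C)(C)[Si](C)(C)OC/C(I)=C/[C@@H](O)C[C@@]1(C)COC(C)(C)O1 | intermediate
15 | (5S)-3-({[tert-butyl(dimethyl)silyl]oxy}methyl)-5-{[(4S)-2,2,4-trimethyl-1,3-dioxolan-4-yl]methyl}furan-2(5H)-one | CC(C)(C)[Si](C)(C)OCC1=C[C@H](C[C@@]2(C)COC(C)(C)O2)OC1=O | intermediate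
16 | (5S)-3-(hydroxymethyl)-5-{[(4S)-2,2,4-trimethyl-1,3-dioxolan-4-yl]methyl}furan-2(5H)-one | OCC1=C[C@H](C[C@@]2(C)COC(C)(C)O2)OC1=O | intermediate
17 | (5S)-3-(bromomethyl)-5-{[(4S)-2,2,4-trimethyl-1,3-dioxolan-4-yl]methyl}furan-2(5H)-one | BrCC1=C[C@H](C[C@@]2(C)COC(C)(C)O2)OC1=O | intermediate
18 | (2Z)-3-methylpent-2-en-4-yn-1-ol | C#C/C(C)=C\CO | starting material
19 | (2Z)-3-methylpent-2-en-4-ynal | C#C/C(C)=C\C=O | intermediate
20 | (4S,5S)-4-[(1R,2Z)-1-hydroxy-3-methylpent-2-en-4-yn-1-yl]-3-methylidene-5-{[(4S)-2,2,4-trimethyl-1,3-dioxolan-4-yl]methyl}oxolan-2-one | C=C1C(=O)O[C@@H](C[C@@]2(C)COC(C)(C)O2)[C@@H]1[C@H](O)/C=C(C)\C#C | intermediate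
21 | (4R,5S)-4-[(1R,2Z)-1-{[tert-butyl(dimethyl)silyl]oxy}-3-methylpent-2-en-4-yn-1-yl]-3-methylidene-5-{[(4S)-2,2,4-trimethyl-1,3-dioxolan-4-yl]methyl}oxolan-2-one | C=C1C(=O)O[C@@H](C[C@@]2(C)COC(C)(C)O2)[C@@H]1[C@H](O[Si](C)(C)C(C)(C)C)/C=C(C)\C#C | intermediate
22 | (4R,5S)-4-[(1R,2Z)-1-{[tert-butyl(dimethyl)silyl]oxy}-3-methylpent-2-en-4-yn-1-yl]-5-[(2S)-2,3-dihydroxy-2-methylpropyl]-3-methylideneoxolan-2-one | C=C1C(=O)O[C@@H](C[C@](C)(O)CO)[C@@H]1[C@H](O[Si](C)(C)C(C)(C)C)/C=C(C)\C#C | intermediate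
23 | (2S)-3-[(2S,3R)-3-[(1R,2Z)-1-{[tert-butyl(dimethyl)silyl]oxy}-3-methylpent-2-en-4-yn-1-yl]-4-methylidene-5-oxooxolan-2-yl]-2-hydroxy-2-methylpropanal | C=C1C(=O)O[C@@H](C[C@](C)(O)C=O)[C@@H]1[C@H](O[Si](C)(C)C(C)(C)C)/C=C(C)\C#C | intermediate
24 | (2S)-3-[(2S,3R)-3-[(1R,2Z)-1-{[tert-butyl(dimethyl)silyl]oxy}-3-methylpent-2-en-4-yn-1-yl]-4-methylidene-5-oxooxolan-2-yl]-2-methyl-2-[(triethylsilyl)oxy]propanal | C=C1C(=O)O[C@@H](C[C@](C)(O[Si](CC)(CC)CC)C=O)[C@@H]1[C@H](O[Si](C)(C)C(C)(C)C)/C=C(C)\C#C | intermediate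
25 | (2S)-3-[(2S,3R)-3-[(1R,2Z)-1-{[tert-butyl(dimethyl)silyl]oxy}-5-iodo-3-methylpent-2-en-4-yn-1-yl]-4-methylidene-5-oxooxolan-2-yl]-2-methyl-2-[(triethylsilyl)oxy]propanal | C=C1C(=O)O[C@@H](C[C@](C)(O[Si](CC)(CC)CC)C=O)[C@@H]1[C@H](O[Si](C)(C)C(C)(C)C)/C=C(C)\C#CI | intermediate
26 | (4Z,6R,7R,8S,10S)-6-{[tert-butyl(dimethyl)silyl]oxy}-1-hydroxy-10-[(triethylsilyl)oxy]germacra-4,11(13)-dien-2-yn-12,8-olide (C1 epimers) | C=C1C(=O)O[C@H]2C[C@](C)(O[Si](CC)(CC)CC)C(O)C#C/C(C)=C\[C@@H](O[Si](C)(C)C(C)(C)C)[C@H]12 | intermediate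
27 | (4Z,6R,7R,8S,10S)-6-{[tert-butyl(dimethyl)silyl]oxy}-1-oxo-10-[(triethylsilyl)oxy]germacra-4,11(13)-dien-2-yn-12,8-olide | C=C1C(=O)O[C@H]2C[C@](C)(O[Si](CC)(CC)CC)C(=O)C#C/C(C)=C\[C@@H](O[Si](C)(C)C(C)(C)C)[C@H]12 | intermediate
28 | (4Z,6R,7R,8S,10S)-6-{[tert-butyl(dimethyl)silyl]oxy}-10-hydroxy-1-oxogermacra-4,11(13)-dien-2-yn-12,8-olide | C=C1C(=O)O[C@H]2C[C@](C)(O)C(=O)C#C/C(C)=C\[C@@H](O[Si](C)(C)C(C)(C)C)[C@H]12 | intermediate
29 | (4Z,6R,7R,8S,10S)-6-{[tert-butyl(dimethyl)silyl]oxy}-3,10-epoxy-1-oxogermacra-2,4,11(13)-trien-12,8-olide | C=C1C(=O)O[C@H]2C[C@]3(C)OC(=CC3=O)/C(C)=C\[C@@H](O[Si](C)(C)C(C)(C)C)[C@H]12 | intermediate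
30 | (4Z,6R,7S,8S,10S)-3,10-epoxy-6-hydroxy-1-oxogermacra-2,4,11(13)-trien-12,8-olide | C=C1C(=O)O[C@H]2C[C@]3(C)OC(=CC3=O)/C(C)=C\[C@@H](O)[C@H]12 | intermediate
31 | angelic acid, (2Z)-2-methylbut-2-enoic acid | C/C=C(/C)C(=O)O | starting material
32 | (2Z)-2-methylbut-2-en-1-ol | C/C=C(/C)CO | intermediate
33 | [(2R,3S)-2,3-dimethyloxiran-2-yl]methanol | OC[C@@]1(C)O[C@H]1C | intermediate
34 | (2S,3S)-2,3-dimethyloxirane-2-carboxylic acid | OC(=O)[C@@]1(C)O[C@H]1C | intermediate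
35 | (4Z,6S,7R,8S,10S)-6-{[(2S,3S)-2,3-dimethyloxirane-2-carbonyl]oxy}-3,10-epoxy-1-oxogermacra-2,4,11(13)-trien-12,8-olide | C=C1C(=O)O[C@H]2C[C@]3(C)OC(=CC3=O)/C(C)=C\[C@H](OC(=O)[C@@]3(C)O[C@H]3C)[C@H]12 | target

## Step count and risks

Total step count: 28. Longest linear sequence: 24 steps (steps 1–12, 14–24 and 28, from L-malic acid).

**Step 20, ten-membered ring closure.** The strained enyne ring may close poorly, or the iodoalkyne may simply be reduced. The fallback sets out from 24 and comes back at 29. Markovnikov hydration of the terminal alkyne (Ph3PAuNTf2 cat., MeOH/H2O) gives the (Z)-methyl enone aldehyde F3. An intramolecular boron aldol reaction (Bu2BOTf, iPr2NEt, CH2Cl2, −78 °C, 0.002 M) closes C1–C2 to the cyclic β-hydroxy ketone F4. Dess–Martin oxidation gives the cyclic 1,3-diketone F5. HF·pyridine/pyridine removes the TES group to give the hydroxy diketone F6, and TsOH in toluene dehydrates it to the furanone 29 (the classical acid route to 3(2H)-furanones).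

**Step 28, Mitsunobu esterification.** The alcohol is hindered and the acid is α,α-disubstituted, so the coupling may stall or eliminate. The fallback sets out from 30 (with 34) and comes back at 35. Chloromethanesulfonyl chloride and pyridine in CH2Cl2 at 0 °C give the (6R)-chloromethanesulfonate F7. Displacement with caesium (2S,3S)-2,3-dimethyloxirane-2-carboxylate F8 (from 34 and Cs2CO3) and 18-crown-6 in toluene at 40 °C gives 35 with inversion at C6.

**Step 9, hydroalumination–iodination.** The alkenylaluminate carries a β-silyloxy group and can eliminate to an allene, and the product must keep its geometry for the carbonylation. The fallback sets out from 12 and comes back at 17. Semi-hydrogenation (H2, Pd/CaCO3 poisoned with Pb(OAc)2, quinoline, EtOAc) gives the (2S,3Z)-alkenol F1. Esterification with 2-(bromomethyl)prop-2-enoic acid (N,N'-diisopropylcarbodiimide, DMAP cat., CH2Cl2, 0 °C) gives the 2-(bromomethyl)acrylate F2. Ring-closing metathesis (second-generation Hoveyda–Grubbs catalyst, toluene, 80 °C) closes the butenolide and gives 17 directly.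

## Further compounds

F1 | step 9 | (2S,3Z)-5-{[tert-butyl(dimethyl)silyl]oxy}-1-[(4S)-2,2,4-trimethyl-1,3-dioxolan-4-yl]pent-3-en-2-ol | CC(C)(C)[Si](C)(C)OC/C=C\[C@@H](O)C[C@@]1(C)COC(C)(C)O1
F2 | step 9 | (2S,3Z)-5-{[tert-butyl(dimethyl)silyl]oxy}-1-[(4S)-2,2,4-trimethyl-1,3-dioxolan-4-yl]pent-3-en-2-yl 2-(bromomethyl)prop-2-enoate | CC(C)(C)[Si](C)(C)OC/C=C\[C@@H](OC(=O)C(=C)CBr)C[C@@]1(C)COC(C)(C)O1
F3 | step 20 | (2S)-3-[(2S,3R)-3-[(1R,2Z)-1-{[tert-butyl(dimethyl)silyl]oxy}-3-methyl-4-oxopent-2-en-1-yl]-4-methylidene-5-oxooxolan-2-yl]-2-methyl-2-[(triethylsilyl)oxy]propanal | C=C1C(=O)O[C@@H](C[C@](C)(O[Si](CC)(CC)CC)C=O)[C@@H]1[C@H](O[Si](C)(C)C(C)(C)C)/C=C(C)\C(C)=O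
F4 | step 20 | (4Z,6R,7R,8S,10S)-6-{[tert-butyl(dimethyl)silyl]oxy}-1-hydroxy-3-oxo-10-[(triethylsilyl)oxy]germacra-4,11(13)-dien-12,8-olide (C1 epimers) | C=C1C(=O)O[C@H]2C[C@](C)(O[Si](CC)(CC)CC)C(O)CC(=O)/C(C)=C\[C@@H](O[Si](C)(C)C(C)(C)C)[C@H]12
F5 | step 20 | (4Z,6R,7R,8S,10S)-6-{[tert-butyl(dimethyl)silyl]oxy}-1,3-dioxo-10-[(triethylsilyl)oxy]germacra-4,11(13)-dien-12,8-olide | C=C1C(=O)O[C@H]2C[C@](C)(O[Si](CC)(CC)CC)C(=O)CC(=O)/C(C)=C\[C@@H](O[Si](C)(C)C(C)(C)C)[C@H]12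
F6 | step 20 | (4Z,6R,7R,8S,10S)-6-{[tert-butyl(dimethyl)silyl]oxy}-10-hydroxy-1,3-dioxogermacra-4,11(13)-dien-12,8-olide | C=C1C(=O)O[C@H]2C[C@](C)(O)C(=O)CC(=O)/C(C)=C\[C@@H](O[Si](C)(C)C(C)(C)C)[C@H]12
F7 | step 28 | (4Z,6R,7R,8S,10S)-6-[(chloromethanesulfonyl)oxy]-3,10-epoxy-1-oxogermacra-2,4,11(13)-trien-12,8-olide | C=C1C(=O)O[C@H]2C[C@]3(C)OC(=CC3=O)/C(C)=C\[C@@H](OS(=O)(=O)CCl)[C@H]12
F8 | step 28 | caesium (2S,3S)-2,3-dimethyloxirane-2-carboxylate | [Cs+].[O-]C(=O)[C@@]1(C)O[C@H]1C
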